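Isochromene numbering: C1, O2, C3, C4, C4a, C5, C6 (ketone), C7 (methyl carbinol), C8 (ester carbon), C8a. Read outward from C4, the atoms C3, O2 and the three carbons of the propenoic acid chain are a ring-opened furan (C3 = the furan carbon bonded to C4, O2 = the ring oxygen, the carboxyl carbon = the far α-carbon). C1 is the end of a vinylogous ester C1=C8a–C4a=C5–C6=O, so the pyran ring (O2, C1, C8a, C4a, C4, C3) can be closed by opening a furan.
Cuts, in retrosynthetic order: the C8–O acyl bond (orsellinate); CO2H back to CHO; C1–O2 together with re-closure of the side chain onto O2 (a 2-furyl group on C4); C4–C4a (dienyllithium plus furfural); C8a=C1 (Wittig); the C6 and C8a oxygens (singlet oxygen on a diene); C7–CH3 back to C7–CO2H.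
Forward: the carbocycle is the ring of benzoic acid. It is oxygenated and given C1 and the furfuryl arm, and the pyran ring closes in the key step. The aryl ester goes on only afterwards, because an acyloxy group on C8 beside the C8a=C1 enol ether would be an allylic leaving group under the acid.
Stereochemistry: C7 and C8 (both R, oxygens cis) come together from the enzymatic ipso,ortho cis-dihydroxylation of benzoic acid and stay locked in a cis-fused acetonide. Every other stereo element made on the way (C4, C6, C8a, enol ether geometry) is erased.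

Key step: step 13

Assumption: isochromene numbering is used for all intermediates; α is the ring face carrying the C7 and C8 oxygens and β the face carrying the C7 carbon substituent; C4 epimers and E/Z isomers of the C8a=C1 enol ether are carried as mixtures and left open in the SMILES because step 13 erases both.

Step 1
Reactants: 1 benzoic acid
Product: 2 (1S,2R)-1,2-dihydroxycyclohexa-3,5-diene-1-carboxylic acid
Conditions: Cupriavidus necator B9 whole cells (benzoate 1,2-dioxygenase, diol dehydrogenase-deficient), sodium benzoate feed, fructose, mineral salts medium, air, 30 °C; acidify to pH 3, EtOAc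
Reagents that add atoms: dioxygen, O=O
Why: Enzymatic arene cis-dihydroxylation adds O2 to the ipso and ortho carbons from one face and should set the quaternary C7 and C8 together in the (1S,2R) series as a single enantiomer.

Step 2
Reactants: 2 diol acid
Product: 3 (3aS,7aR)-2,2-dimethyl-3a,7a-dihydro-1,3-benzodioxole-3a-carboxylic acid
Conditions: 2,2-dimethoxypropane, TsOH·H2O (cat.), acetone, rt
Reagents that add atoms: 2,2-dimethoxypropane, COC(C)(C)OC
Why: Acid-catalysed transacetalisation ties the cis-diol into a cis-fused dioxolane, which masks both hydroxyls for the hydride, ylide and organolithium steps and later holds C8, while it is α to a ketone, in its only unstrained configuration.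

Step 3
Reactants: 3 acetonide acid
Product: 4 [(3aR,7aR)-2,2-dimethyl-3a,7a-dihydro-1,3-benzodioxol-3a-yl]methanol
Conditions: LiAlH4, THF, 0 °C to reflux
Reagents that add atoms: none
Why: LiAlH4 reduction of a carboxylic acid to the primary alcohol, with the unactivated diene and the acetal inert to hydride.

Step 4
Reactants: 4 primary alcohol
Product: 5 p-toluenesulfonate of 4
Conditions: TsCl, DMAP (cat.), pyridine, 0 °C to rt
Reagents that add atoms: p-toluenesulfonyl chloride, Cc1ccc(cc1)S(=O)(=O)Cl
Why: Sulfonylation of the only free hydroxyl turns the neopentyl-type carbinol into a leaving group.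

Step 5
Reactants: 5 tosylate
Product: 6 (3aS,7aR)-2,2,3a-trimethyl-3a,7a-dihydro-1,3-benzodioxole (diene C8a=C4a–C5=C6 with the C7 methyl group)
Conditions: LiEt3BH, THF, reflux
Reagents that add atoms: none
Why: SN2 hydride displacement of a hindered primary sulfonate by LiEt3BH, the usual reagent for neopentyl-type centres, converts the former carboxyl carbon into the C7 methyl group without touching C7 or C8.

Step 6
Reactants: 6 methyl diene acetonide
Product: 7 6β,8aβ-endoperoxide (2,3-dioxabicyclo[2.2.2]oct-5-ene, peroxide bridge anti to the acetonide)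
Conditions: O2, tetraphenylporphyrin (cat.), hν (visible), CH2Cl2, −78 °C
Reagents that add atoms: dioxygen, O=O
Why: [4+2] cycloaddition of singlet oxygen across the diene termini C8a and C6, from the β face because the acetonide shields the α face, oxygenates both carbons in one operation (both new centres are erased later).

Step 7
Reactants: 7 endoperoxide
Product: 9 6β-triethylsilyloxy C8a enone acetonide, via hydroxy enone 8 (not isolated)
Conditions: Et3N (cat.), CH2Cl2, 0 °C; then TESCl, imidazole, 0 °C to rt
Reagents that add atoms: chlorotriethylsilane, CC[Si](Cl)(CC)CC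
Why: In this Kornblum–DeLaMare fragmentation the amine should remove the bridgehead proton on C8a, flanked only by C8–H, rather than the one on C6, screened by the C7 methyl group on the peroxide face, so that C8a becomes the ketone and C6 keeps its β-hydroxyl, which is capped in the same flask.

Step 8
Reactants: 9 silyloxy enone
Product: 10 C4a iodide of 9 (2-iodoenone)
Conditions: I2, pyridine–CH2Cl2 1:1, 0 °C to rt
Reagents that add atoms: iodine, II
Why: α-Iodination of an enone by pyridine conjugate addition, enolate iodination and elimination (Baylis–Hillman-type mechanism) can deliver iodine only to C4a, the α-vinylic carbon of the C8a ketone.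

Step 9
Reactants: 10 iodoenone
Product: 11 C8a methoxymethylene iodo diene (C1=C8a–C4a(I)=C5)
Conditions: MeOCH2PPh3Cl, KN(SiMe3)2, THF, −78 to 0 °C
Reagents that add atoms: (methoxymethyl)triphenylphosphonium chloride, [Cl-].COC[P+](c1ccccc1)(c1ccccc1)c1ccccc1
Why: Wittig olefination with the small, reactive methoxymethylene ylide brings in C1 by 1,2-attack on the iodine-activated ketone at low temperature, and either enol ether geometry serves.

Step 10
Reactants: 11 iodo diene; 12 furfural
Product: 15 C4 furfuryl methyl ether with C6 silyl ether, via vinyllithium 13 (not isolated), via lithium alkoxide 14 (not isolated)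
Conditions: t-BuLi (2.1 equiv), Et2O, −78 °C; 12; then MeI, DMPU, −78 °C to rt
Reagents that add atoms: iodomethane, CI
Why: Iodine–lithium exchange, 1,2-addition of the dienyllithium to the non-enolisable aldehyde (forms C4–C4a) and Williamson methylation of the alkoxide follow each other in one flask, with C4 formed without control (harmless, it becomes planar in step 13) and the carbinol never set free next to C1.

Step 11
Reactants: 15 silyl ether
Product: 16 6β-carbinol
Conditions: Bu4NF, THF, 0 °C
Reagents that add atoms: none
Why: Fluoride cleavage of the silyl ether proceeds under non-acidic conditions that the acid-labile 1-methoxydiene tolerates.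

Step 12
Reactants: 16 dienyl carbinol
Product: 17 key-step precursor (C6 ketone, C5=C4a, C4a–CH(OMe)(2-furyl), C8a=CHOMe, (7R,8R)-7,8-acetonide)
Conditions: MnO2 (activated, excess), CH2Cl2, rt
Reagents that add atoms: none
Why: MnO2 oxidation of the allylic alcohol under neutral conditions installs the C6 ketone and turns the labile methoxydiene into the stable push–pull system C1=C8a–C4a=C5–C6=O.

Step 13
Reactants: 17 furfuryl methyl ether
Product: 20 (7R,8R)-7,8-O-isopropylidene side-chain enal, via methoxydihydrofuran 18 (not isolated), via dimethyl acetal 19 (not isolated)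
Conditions: Dy(OTf)3 (10 mol %), MeOH–MeCN 1:9, 3 Å molecular sieves, 0.01 M, 70 °C; then H2O, rt
Reagents that add atoms: water, O
Why: Proposed new method: Dy(OTf)3 ionises the C4–OMe bond of 17 to a furan-stabilised cation; methanol capture at C4 merely regenerates 17, whereas capture at the far furan α-carbon gives the 2-alkylidene-5-methoxy-2,5-dihydrofuran 18, whose ring acetal C–O bond then breaks so that the former furan oxygen becomes an enol oxygen on C3, C3=C4 is already in place and the remaining three furan carbons become the acetal-masked enal. This oxygen adds to C1, the terminus of the vinylogous methyl ester C1=C8a–C4a=C5–C6=O, and methanol leaves, a 6-endo-trig addition–elimination that forms C1–O2 and closes the pyran ring (O2, C1, C8a, C4a, C4, C3) to give 19, after which added water hydrolyses the acetal and the donor–acceptor enal equilibrates to the E isomer 20. The closest known reaction types are the Piancatelli rearrangement of 2-furyl carbinols with its Dy(OTf)3-catalysed amine and alcohol variants, the acid alcoholysis of furfuryl alcohols to levulinates, which runs through the same 5-alkoxy-2-methylene-2,5-dihydrofuran, and acid-induced furan ring-opening/recyclisation to benzo-fused heterocycles. No stereocentre is made: C4 turns planar, and C7 and C8 are spectators inside the cis-fused acetonide, which also makes any allylic ionisation at C8 reversible and retentive. Chemoselectivity hinges on C–O bond formation at C1 being faster than the 4π-conrotatory closure to a cyclopentenone that normally follows furan opening; the enol oxygen and C1 sit on neighbouring ring carbons in a 1,6 relationship, and the electron-poor dienone on the cation terminus slows the electrocyclisation. A methyl ether in dry methanol is used instead of a free carbinol in water because a C4 hydroxyl would add to C1 in a five-membered mode and aromatise irreversibly to a ring-fused bifuran, whereas every unproductive capture by methanol is degenerate.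

Step 14
Reactants: 20 enal acetonide
Product: 21 (E)-3-[(7R,8R)-7,8-dihydroxy-7-methyl-6-oxo-7,8-dihydro-6H-isochromen-3-yl]prop-2-enal
Conditions: TFA–H2O 9:1, CH2Cl2, 0 °C
Reagents that add atoms: none
Why: Aqueous-acid hydrolysis of the isopropylidene acetal breaks only the O–CMe2 bonds, so C7 and C8 keep their configuration, and the isochromenone core, itself formed under acid catalysis, is only protonated reversibly.

Step 15
Reactants: 22 orsellinic acid
Product: 23 tert-butyldimethylsilyl 2,4-bis(tert-butyldimethylsilyloxy)-6-methylbenzoate
Conditions: TBSCl (3.5 equiv), imidazole, DMF, rt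
Reagents that add atoms: tert-butyldimethylsilyl chloride, CC(C)(C)[Si](C)(C)Cl
Why: Exhaustive silylation masks both phenols and gives the silyl ester that serves as the acid chloride precursor.

Step 16
Reactants: 21 diol enal; 23 silyl ester
Product: 25 C8 bis-silyl orsellinate enal, via acid chloride 24 (not isolated)
Conditions: 23, (COCl)2, DMF (cat.), CH2Cl2, 0 °C to rt, concentrate; then 21, Et3N, DMAP (cat.), CH2Cl2, 0 °C to rt
Reagents that add atoms: none
Why: Oxalyl chloride with catalytic DMF converts the silyl ester into the acid chloride under neutral conditions, and DMAP-catalysed acylation takes the secondary C8 hydroxyl in preference to the tertiary C7 hydroxyl with retention, since the C8–O bond is not broken.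

Step 17
Reactants: 25 ester enal
Product: 26 bis-silyl ether of the target
Conditions: NaClO2, NaH2PO4, 2-methyl-2-butene, t-BuOH–H2O, 0 °C to rt
Reagents that add atoms: sodium chlorite, [Na+].[O-]Cl=O
Why: Pinnick oxidation converts the enal into the E-acrylic acid near pH 4 without touching the alkenes, the ester or the aryl silyl ethers, with 2-methyl-2-butene intercepting HOCl.

Step 18
Reactants: 26 bis-silyl ether
Product: 27 target
Conditions: HF·pyridine, THF, 0 °C
Reagents that add atoms: none
Why: Fluoride-driven cleavage of the two aryl silyl ethers is fast at 0 °C and avoids both strong acid, which could ionise the allylic C8 ester, and base, which would open the pyran.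

Compound list
1 | benzoic acid | O=C(O)c1ccccc1 | starting material
2 | (1S,2R)-1,2-dihydroxycyclohexa-3,5-diene-1-carboxylic acid | OC(=O)[C@@]1(O)[C@H](O)C=CC=C1 | intermediate
3 | (3aS,7aR)-2,2-dimethyl-3a,7a-dihydro-1,3-benzodioxole-3a-carboxylic acid (acetonide of 2) | OC(=O)[C@@]12OC(C)(C)O[C@@H]1C=CC=C2 | intermediate
4 | [(3aR,7aR)-2,2-dimethyl-3a,7a-dihydro-1,3-benzodioxol-3a-yl]methanol | OC[C@@]12OC(C)(C)O[C@@H]1C=CC=C2 | intermediate
5 | p-toluenesulfonate of 4 | Cc1ccc(cc1)S(=O)(=O)OC[C@@]12OC(C)(C)O[C@@H]1C=CC=C2 | intermediate
6 | (3aS,7aR)-2,2,3a-trimethyl-3a,7a-dihydro-1,3-benzodioxole (C7 methyl β, 7,8-acetonide α) | C[C@@]12OC(C)(C)O[C@@H]1C=CC=C2 | intermediate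
7 | 6β,8aβ-endoperoxide of 6 (peroxide bridge anti to the acetonide) | C[C@@]12OC(C)(C)O[C@@H]1[C@@H]3C=C[C@H]2OO3 | intermediate
8 | hydroxy enone: C8a ketone, C4a=C5, 6β-OH, 7,8-acetonide | C[C@@]12OC(C)(C)O[C@@H]1C(=O)C=C[C@H]2O | intermediate
9 | triethylsilyl ether of 8 | C[C@@]12OC(C)(C)O[C@@H]1C(=O)C=C[C@H]2O[Si](CC)(CC)CC | intermediate
10 | C4a iodide of 9 | C[C@@]12OC(C)(C)O[C@@H]1C(=O)C(I)=C[C@H]2O[Si](CC)(CC)CC | intermediate
11 | C8a methoxymethylene iodo diene (E/Z mixture) | C[C@@]12OC(C)(C)O[C@@H]1C(=COC)C(I)=C[C@H]2O[Si](CC)(CC)CC | intermediate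
12 | furfural | O=Cc1ccco1 | starting material
13 | C4a dienyllithium from 11 | C[C@@]12OC(C)(C)O[C@@H]1C(=COC)C([Li])=C[C@H]2O[Si](CC)(CC)CC | intermediate
14 | lithium alkoxide of the C4 furyl carbinol (C4 epimers) | [Li+].C[C@@]12OC(C)(C)O[C@@H]1C(=COC)C(C([O-])c3ccco3)=C[C@H]2O[Si](CC)(CC)CC | intermediate
15 | C4 furfuryl methyl ether, C6 triethylsilyl ether (C4 epimers) | C[C@@]12OC(C)(C)O[C@@H]1C(=COC)C(C(OC)c3ccco3)=C[C@H]2O[Si](CC)(CC)CC | intermediate
16 | 6β-carbinol from 15 | C[C@@]12OC(C)(C)O[C@@H]1C(=COC)C(C(OC)c3ccco3)=C[C@H]2O | intermediate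
17 | key-step precursor: C6 ketone, C5=C4a, C4a–CH(OMe)(2-furyl), C8a=CHOMe, (7R,8R)-7,8-acetonide | C[C@@]12OC(C)(C)O[C@@H]1C(=COC)C(C(OC)c3ccco3)=CC2=O | intermediate
18 | 2-alkylidene-5-methoxy-2,5-dihydrofuran (C4=C3 exocyclic, OMe on the far α-carbon) | C[C@@]12OC(C)(C)O[C@@H]1C(=COC)C(C=C3C=CC(OC)O3)=CC2=O | intermediate
19 | pyran-closed dimethyl acetal of 20 | C[C@@]12OC(C)(C)O[C@@H]1C3=COC(C=CC(OC)OC)=CC3=CC2=O | intermediate
20 | (E)-3-[(7R,8R)-7,8-(isopropylidenedioxy)-7-methyl-6-oxo-7,8-dihydro-6H-isochromen-3-yl]prop-2-enal | C[C@@]12OC(C)(C)O[C@@H]1C3=COC(/C=C/C=O)=CC3=CC2=O | intermediate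
21 | (E)-3-[(7R,8R)-7,8-dihydroxy-7-methyl-6-oxo-7,8-dihydro-6H-isochromen-3-yl]prop-2-enal | O[C@@H]1C2=COC(/C=C/C=O)=CC2=CC(=O)[C@]1(C)O | intermediate
22 | orsellinic acid | Cc1cc(O)cc(O)c1C(=O)O | starting material
23 | tert-butyldimethylsilyl 2,4-bis(tert-butyldimethylsilyloxy)-6-methylbenzoate | CC(C)(C)[Si](C)(C)OC(=O)c1c(C)cc(O[Si](C)(C)C(C)(C)C)cc1O[Si](C)(C)C(C)(C)C | intermediate
24 | 2,4-bis(tert-butyldimethylsilyloxy)-6-methylbenzoyl chloride | Cc1cc(O[Si](C)(C)C(C)(C)C)cc(O[Si](C)(C)C(C)(C)C)c1C(=O)Cl | intermediate
25 | (7R,8R)-C8 bis-silyl orsellinate of 21 | Cc1cc(O[Si](C)(C)C(C)(C)C)cc(O[Si](C)(C)C(C)(C)C)c1C(=O)O[C@@H]1C2=COC(/C=C/C=O)=CC2=CC(=O)[C@]1(C)O | intermediate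
26 | bis(tert-butyldimethylsilyl) ether of the target | Cc1cc(O[Si](C)(C)C(C)(C)C)cc(O[Si](C)(C)C(C)(C)C)c1C(=O)O[C@@H]1C2=COC(/C=C/C(=O)O)=CC2=CC(=O)[C@]1(C)O | intermediate
27 | (7R,8R)-3-[(E)-2-carboxyethenyl]-7-hydroxy-7-methyl-6-oxo-7,8-dihydro-6H-isochromen-8-yl 2,4-dihydroxy-6-methylbenzoate | Cc1cc(O)cc(O)c1C(=O)O[C@@H]1C2=COC(/C=C/C(=O)O)=CC2=CC(=O)[C@]1(C)O | target

Total step count: 18. Longest linear sequence: 17 (steps 1–14 and 16–18).

Steps most likely to fail

Step 13 (new method). After the furan opens, 4π-conrotatory closure to a cyclopentenone may outrun attack of the enol oxygen on C1. Intermolecular attack of a second furan on the furfuryl cation may do the same. The fallback uses known chemistry and takes C3 from an alkyne instead of a furan. It sets out from 11. Sonogashira coupling (PdCl2(PPh3)2, CuI, Et3N) with commercial (E)-pent-2-en-4-yn-1-ol gives the C4a enynol F1. Bu4NF frees the C6 carbinol to give the diol F2, and MnO2 oxidises both allylic alcohols at once to the keto enynal F3. AgOTf with a little TFA in wet 1,2-dichloroethane then hydrolyses the methoxymethylene group to its hydroxymethylene tautomer. The oxygen of that tautomer adds 6-endo-dig to the silver-activated alkyne, the standard cycloisomerisation entry to isochromene cores. The route is rejoined at 20.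

Step 9. Enolisation of the C8a ketone toward C8 by the basic ylide, followed by β-elimination of the C7 oxygen and aromatisation, may compete with olefination. The fallback sets out from 10. MeOCH(Li)SiMe3 (from MeOCH2SiMe3 and s-BuLi) is made less basic by transmetalation with CeCl3 and adds to C8a to give the β-hydroxysilane F4. KH in THF then triggers the Peterson elimination, and the route is rejoined at 11.

Step 7. Proton abstraction at the wrong bridgehead (C6–H) would place the ketone on C6 and leave C4a without an α-carbonyl handle. The fallback sets out from 7. Thiourea in MeOH reduces the O–O bond to the cis-6,8a-enediol F5. TEMPO with PhI(OAc)2, an oxidant very sensitive to crowding, should oxidise the C8a carbinol and leave the neopentyl-type C6 carbinol, which gives 8. Silylation as in step 7 rejoins the route at 9.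

Further compounds
F1 | step 13 | C4a (E)-5-hydroxypent-3-en-1-ynyl diene, C6 triethylsilyl ether | C[C@@]12OC(C)(C)O[C@@H]1C(=COC)C(C#C/C=C/CO)=C[C@H]2O[Si](CC)(CC)CC
F2 | step 13 | diol from F1 (6β-OH and primary allylic OH) | C[C@@]12OC(C)(C)O[C@@H]1C(=COC)C(C#C/C=C/CO)=C[C@H]2O
F3 | step 13 | keto enynal (C6 ketone, C4a–C≡C–CH=CH–CHO, C8a=CHOMe) | C[C@@]12OC(C)(C)O[C@@H]1C(=COC)C(C#C/C=C/C=O)=CC2=O
F4 | step 9 | C8a tertiary carbinol bearing CH(OMe)SiMe3 (β-hydroxysilane, isomer mixture) | C[C@@]12OC(C)(C)O[C@@H]1C(O)(C(OC)[Si](C)(C)C)C(I)=C[C@H]2O[Si](CC)(CC)CC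
F5 | step 7 | 6β,8aβ-enediol acetonide | C[C@@]12OC(C)(C)O[C@@H]1[C@@H](O)C=C[C@H]2O
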